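I was asked how far the flask gets by 50 min and how the two hands share that.

- part of the left-handed substrate and right-handed substrate charged together that has reacted at 50 min
- excess of left-handed product over right-handed product in the product at 50 min
- excess of right-handed substrate over left-handed substrate among what is left of the two at 50 min

in all of them: left-handed substrate 0.80 M; right-handed substrate 0.80 M
- elm: reagent 0.80 M; free catalyst 20 mM; run made earlier
- ash: reagent 1.8 M; free catalyst 20 mM; run made earlier
- maple: reagent 1.2 M; free catalyst 40 mM; run made earlier
- flask: reagent 1.20 M; free catalyst 20 mM; time 50 min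

| run | time / min | left-handed substrate / % | right-handed substrate / % | left-handed product / % |
|---|---|---|---|---|
| elm | 2.00 | 6.9 | 46.4 | 43.5 |
| elm | 6.00 | 3.7 | 47.0 | 46.3 |
| elm | 10.0 | 3.7 | 48.0 | 46.4 |
| elm | 15.0 | 3.1 | 47.6 | 46.5 |
| elm | 25.0 | 3.8 | 46.9 | 46.5 |
| elm | 30.0 | 2.2 | 47.4 | 47.0 |
| ash | 2.50 | 0.4 | 37.9 | 50.2 |
| ash | 4.00 | 0 | 35.8 | 50.5 |
| ash | 6.00 | 0.1 | 34.6 | 50.2 |
| ash | 10.0 | 0 | 33.2 | 49.9 |
| ash | 20.0 | 0 | 29.4 | 50.4 |
| ash | 30.0 | 0.3 | 27.1 | 49.9 |
| maple | 2.50 | 0 | 42.5 | 50.1 |
| maple | 5.00 | 0.1 | 40.6 | 49.9 |
| maple | 8.00 | 0.9 | 40.0 | 50.4 |
| maple | 15.0 | 0 | 37.9 | 50.2 |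
| maple | 30.0 | 0.2 | 35.7 | 50.7 |

(scatter of a reading: 0.5 percentage points)

- free catalyst is single-handed; left-handed substrate and right-handed substrate are mirror images of each other, charged as a racemate, each of them at the stated concentration
- the numbers in the tables scatter with a standard deviation of 0.5 percentage points
- reactions considered so far: 2 free catalyst -> spent catalyst A; free catalyst <-> dormant form; reagent + catalyst intermediate B -> free catalyst + right-handed product; free catalyst + left-handed substrate <-> catalyst intermediate A; reagent + free catalyst -> spent catalyst B; reagent + catalyst intermediate A -> free catalyst + left-handed product; free catalyst + right-handed substrate <-> catalyst intermediate B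
- an excess is the difference of the two amounts in percent of their sum
- an excess is below zero if the other one leads

The charges came first. Each product takes one reagent, and in the flask the reagent was charged below the two substrates together, so I wrote its balance. Reagent charged as a fraction of both substrates charged was 75.0% in the flask; I called this the reagent ceiling.

The elm run had a ceiling of 50.0% and read 50.4% reacted at 30.0 min, so there the reagent was the limiting reagent. But the maple run, with the flask's ceiling and twice its catalyst, read 64.1% at 30.0 min, below that ceiling. The ash run read 72.6% at 30.0 min against a ceiling of 112%. So I took the catalyst to be failing in those two runs, and I expected the flask to stay below its ceiling.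

The forecast gave 63.4% reacted, a product excess of 57.7% and a substrate excess of 99.9%. Its ground was this: “The flask has the same stoichiometry as maple”. On my balance, that left 15.5% of the reagent charge unused.

The flask gave 63.8%, 56.9% and >99.9%, so the forecast held.

    2 free catalyst → spent catalyst A (k = 2.66 /M/s)
    free catalyst ⇌ dormant form (K = 3.67, k = 0.00822 /s)
    reagent + catalyst intermediate B → free catalyst + right-handed product (k = 0.315 /M/s)
    free catalyst + left-handed substrate ⇌ catalyst intermediate A (K = 12.3 /M, k = 20.3 /M/s)
    reagent + free catalyst → spent catalyst B (k = 0.00190 /M/s)
    reagent + catalyst intermediate A → free catalyst + left-handed product (k = 2.61 /M/s)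
    free catalyst + right-handed substrate ⇌ catalyst intermediate B (K = 1.64 /M, k = 15.4 /M/s)

Against the ceiling, that left 14.9% of the reagent charge unused in the flask. In the flask, half of the turnover of the passing of free catalyst and right-handed substrate into catalyst intermediate B up to 50 min was done by 3.31 min, and at 50.0 min spent catalyst A held 84.7% of the catalyst charged, against 1.49% free.

A neighbour flask charged with 0.30 M of reagent has a ceiling of 18.7%. Computed, it reached 19.0% reacted, of which 18.7% stood as the two products, with 0% reagent left.

The runs stem from a simulated flask for substances that don't exist, noise included.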